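## Retrosynthetic overview

1. Last: the ten-membered carbocycle and the γ-lactone are made together by forming C6–C7 through an intramolecular CrCl2 allylation of a (Z)-enal by a 2-(bromomethyl)acrylate, then lactonisation.
2. Key step: the furanone ring and quaternary C10 come from a gold-catalysed heterocyclisation/1,2-methyl shift of an (R)-2-hydroxy-2-alkynyl ketone, which relays the C1 carbinol chirality to C10.
3. C8–C9 is formed by a syn boron aldol of an α-silyloxy ketone with a bromo enal (from a Morita–Baylis–Hillman adduct); the C8 isobutyrate follows by acylation.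
4. The tertiary carbinol comes from a catalytic enantioselective alkynylation of biacetyl with the silylated (Z)-enynol; the C9 oxygen from a Rubottom oxidation.
5. Ring order: furanone, then ten-membered carbocycle, then α-methylene-γ-lactone.

Assumption: germacrane numbering is used (C1 ketone, C2=C3, C4=C5, C6 lactone carbinol, C7, C8 ester, C9 hydroxyl, C10 quaternary, C11=C13, C12 lactone carbonyl); the target is read as (4Z,6R,7S,8S,9R,10R); the phebox antipode that gives (R)-4 in step 2 would be fixed in the first run.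

## Route

**Step 1**
Reactants: 1 (2Z)-3-methylpent-2-en-4-yn-1-ol
Product: 2 tert-butyl(dimethyl){[(2Z)-3-methylpent-2-en-4-yn-1-yl]oxy}silane
Conditions: TBSCl, imidazole, CH2Cl2, 0 °C → rt
Reagents that add atoms: tert-butyldimethylsilyl chloride, CC(C)(C)[Si](C)(C)Cl
Why: Standard silylation of a primary alcohol; the ether blocks the cycloisomerisation of the free (Z)-enynol to a furan in the later Lewis-acid and gold steps.

**Step 2**
Reactants: 2 tert-butyl(dimethyl){[(2Z)-3-methylpent-2-en-4-yn-1-yl]oxy}silane; 3 butane-2,3-dione (biacetyl)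
Product: 4 (3R,6Z)-8-[(tert-butyldimethylsilyl)oxy]-3-hydroxy-3,6-dimethyloct-6-en-4-yn-2-one
Conditions: Rh(OAc)2(H2O)[iPr-phebox] (5 mol%; the antipode that gives (R)-4; phebox = 2,6-bis(4-isopropyl-4,5-dihydro-1,3-oxazol-2-yl)phenyl), 3 (3 equiv), Et2O, 25 °C
Reagents that add atoms: none
Why: Proposed new method: acetate-assisted deprotonation of the terminal alkyne at the trivalent rhodium centre gives a rhodium acetylide; s-cis biacetyl binds through both carbonyl oxygens in the same two-point fashion as an α-keto ester, the pincer ligand exposes one enantiotopic carbonyl face to alkynyl transfer, and AcOH protonates the rhodium alkoxide to release (R)-4 (this centre becomes C10 in step 9) and regenerate the catalyst; the adduct is a hindered mono-ketone that no longer binds as a 1,2-dicarbonyl, so a second addition is not expected, and the base-free conditions avoid aldol self-condensation of biacetyl; the closest known reaction type is the rhodium-phebox (or Zn(OTf)2/amino alcohol) catalysed enantioselective alkynylation of α-keto esters and trifluoromethyl ketones, here extended to a symmetrical, enolisable dialkyl 1,2-diketone.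

**Step 3**
Reactants: 4 (3R,6Z)-8-[(tert-butyldimethylsilyl)oxy]-3-hydroxy-3,6-dimethyloct-6-en-4-yn-2-one
Product: 7 (3R,6Z)-8-[(tert-butyldimethylsilyl)oxy]-1,3-dihydroxy-3,6-dimethyloct-6-en-4-yn-2-one, via bis(trimethylsilyl) enol ether 5 (not isolated), via bis(trimethylsilyl) siloxy ketone 6 (not isolated)
Conditions: TMSOTf, Et3N, CH2Cl2, 0 °C; pentane, filter; mCPBA, CH2Cl2, −20 °C; citric acid (cat.), MeOH, rt
Reagents that add atoms: meta-chloroperoxybenzoic acid, O=C(OO)c1cccc(Cl)c1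
Why: TMSOTf/Et3N silylates the tertiary hydroxyl and turns the only enolisable position into a terminal silyl enol ether, which reacts with mCPBA far faster than the enyne alkene; epoxidation/1,4-silyl shift and mild acid methanolysis of both trimethylsilyl ethers give the α′-hydroxy ketone without touching the stereocentre or the TBS ether (Rubottom oxidation).

**Step 4**
Reactants: 7 (3R,6Z)-8-[(tert-butyldimethylsilyl)oxy]-1,3-dihydroxy-3,6-dimethyloct-6-en-4-yn-2-one
Product: 8 (3R,6Z)-1,8-bis[(tert-butyldimethylsilyl)oxy]-3-hydroxy-3,6-dimethyloct-6-en-4-yn-2-one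
Conditions: TBSCl (1.1 equiv), imidazole, CH2Cl2, −20 → 0 °C
Reagents that add atoms: tert-butyldimethylsilyl chloride, CC(C)(C)[Si](C)(C)Cl
Why: Imidazole-promoted silylation takes the primary hydroxyl and leaves the hindered tertiary propargylic hydroxyl free, as needed for step 9 (selective O-silylation).

**Step 5**
Reactants: 9 methyl acrylate; 10 2,2-dimethoxyacetaldehyde
Product: 11 methyl 3-hydroxy-4,4-dimethoxy-2-methylidenebutanoate (racemic)
Conditions: 1,4-diazabicyclo[2.2.2]octane (20 mol%), 1,4-dioxane/H2O (1:1), rt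
Reagents that add atoms: none
Why: The amine adds to the acrylate and the zwitterionic enolate attacks the activated aldehyde (Morita–Baylis–Hillman reaction); the racemic carbinol centre is removed in step 6.

**Step 6**
Reactants: 11 methyl 3-hydroxy-4,4-dimethoxy-2-methylidenebutanoate
Product: 13 methyl (2Z)-2-(bromomethyl)-4-oxobut-2-enoate, via bromo acetal 12 (not isolated)
Conditions: NBS, Me2S, CH2Cl2, −20 → 0 °C; then CF3CO2H/H2O (9:1), 0 °C
Reagents that add atoms: N-bromosuccinimide, O=C1CCC(=O)N1Br; water, O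
Why: The alkoxysulfonium salt from 11 is displaced by bromide with allylic transposition (SN2′) to the conjugated (Z)-allylic bromide, ester trans to the acetal carbon, and aqueous acid then unmasks the aldehyde (Corey–Kim-type bromination of a Morita–Baylis–Hillman alcohol, acetal hydrolysis).

**Step 7**
Reactants: 8 (3R,6Z)-1,8-bis[(tert-butyldimethylsilyl)oxy]-3-hydroxy-3,6-dimethyloct-6-en-4-yn-2-one; 13 methyl (2Z)-2-(bromomethyl)-4-oxobut-2-enoate
Product: 15 methyl (2Z,4S,5R,7R,10Z)-2-(bromomethyl)-5,12-bis[(tert-butyldimethylsilyl)oxy]-4,7-dihydroxy-7,10-dimethyl-6-oxododeca-2,10-dien-8-ynoate, via bis(dibutylboryl) Z-enolate 14 (not isolated)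
Conditions: Bu2BOTf (2.3 equiv), iPr2NEt (2.8 equiv), CH2Cl2, −78 → 0 °C; 13 (1.3 equiv), −78 °C; pH 7 buffer, MeOH, 30% H2O2, 0 °C
Reagents that add atoms: none
Why: The Z enol borinate of the α-silyloxy ketone adds to the aldehyde of 13 through a closed Zimmerman–Traxler transition state to give the 8,9-syn adduct, and with the C1–O bond anti to the enolate C–O (dipole-minimised) the aldehyde passes the slim alkynyl group instead of the methyl group, which should set (8S,9R) (boron-mediated syn aldol with 1,3-induction from the α′-stereocentre).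

**Step 8**
Reactants: 15 the aldol adduct of step 7; 16 2-methylpropanoyl chloride
Product: 17 methyl (2Z,4S,5R,7R,10Z)-2-(bromomethyl)-5,12-bis[(tert-butyldimethylsilyl)oxy]-7-hydroxy-7,10-dimethyl-4-[(2-methylpropanoyl)oxy]-6-oxododeca-2,10-dien-8-ynoate
Conditions: pyridine, CH2Cl2, −20 → 0 °C
Reagents that add atoms: none
Why: The acylpyridinium acylates the secondary C8 hydroxyl while the tertiary C1 hydroxyl is inert; no DMAP and ≤0 °C so that the allylic bromide is not quaternised and the β-acyloxy ketone does not eliminate (esterification with an acid chloride).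

**Step 9 (key step)**
Reactants: 17 the C8 isobutyrate of step 8
Product: 18 methyl (2Z,4S,5R)-2-(bromomethyl)-5-[(tert-butyldimethylsilyl)oxy]-5-[(2R)-5-{(2Z)-4-[(tert-butyldimethylsilyl)oxy]but-2-en-2-yl}-2-methyl-3-oxo-2,3-dihydrofuran-2-yl]-4-[(2-methylpropanoyl)oxy]pent-2-enoate
Conditions: AuCl3 (5 mol%), CH2Cl2, 38 °C
Reagents that add atoms: none
Why: Gold activates the alkyne for 5-endo attack by the ketone oxygen, and the cyclic oxocarbenium ion is quenched by a suprafacial 1,2-methyl shift from C1 to C10 (α-ketol-type shift driven by C1=O formation, faster than a hydride shift from C9 because it gives the conjugated hydroxy-furanium ion) followed by protodeauration, so the (R)-carbinol is relayed to (R)-C10 (gold-catalysed heterocyclisation/1,2-alkyl shift of 2-hydroxy-2-alkynyl ketones).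

**Step 10**
Reactants: 18 the furanone of step 9
Product: 19 methyl (2Z,4S,5R)-2-(bromomethyl)-5-hydroxy-5-{(2R)-5-[(2Z)-4-hydroxybut-2-en-2-yl]-2-methyl-3-oxo-2,3-dihydrofuran-2-yl}-4-[(2-methylpropanoyl)oxy]pent-2-enoate
Conditions: 48% aq. HF, MeCN, 0 °C → rt
Reagents that add atoms: none
Why: Acidic fluoride cleaves the primary and the hindered secondary silyl ether without displacing the allylic bromide or moving the isobutyrate (fluoride-mediated desilylation).

**Step 11**
Reactants: 19 the diol of step 10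
Product: 20 methyl (2Z,4S,5R)-2-(bromomethyl)-5-hydroxy-5-{(2R)-2-methyl-3-oxo-5-[(2Z)-4-oxobut-2-en-2-yl]-2,3-dihydrofuran-2-yl}-4-[(2-methylpropanoyl)oxy]pent-2-enoate
Conditions: MnO2 (20 equiv), CH2Cl2, rt
Reagents that add atoms: none
Why: MnO2 oxidises only the allylic primary alcohol and leaves the non-allylic C9 hydroxyl and the (Z)-alkene untouched (allylic alcohol oxidation).

**Step 12**
Reactants: 20 the (Z)-enal of step 11
Product: 22 (4Z,6R,7S,8S,9R,10R)-9-hydroxy-8-(2-methylpropanoyloxy)-1-oxo-3,10-epoxygermacra-2,4,11(13)-trien-12,6-olide (CNP0265772.1), via seco hydroxy ester 21 (not isolated)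
Conditions: CrCl2 (8 equiv), THF, 25 °C, slow addition of 20 (2 mM final); then 1 M HCl, 25 °C
Reagents that add atoms: none
Why: The allylchromium formed from the bromide attacks the aldehyde through C7; the equilibrating allylchromium reacts through a chair transition state that gives the 6,7-anti adduct with the C8 acyloxy group pseudo-equatorial on the rigid furanone/(Z)-alkene template, which should set (6R,7S), and the C6 alkoxide closes the trans-fused α-methylene lactone on acidification (intramolecular Nozaki–Hiyama allylation of Barbier type, lactonisation).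

## Compound list

1 | (2Z)-3-methylpent-2-en-4-yn-1-ol | C#C/C(C)=C\CO | starting material
2 | tert-butyl(dimethyl){[(2Z)-3-methylpent-2-en-4-yn-1-yl]oxy}silane | C#C/C(C)=C\CO[Si](C)(C)C(C)(C)C | intermediate
3 | butane-2,3-dione | CC(=O)C(C)=O | starting material
4 | (3R,6Z)-8-[(tert-butyldimethylsilyl)oxy]-3-hydroxy-3,6-dimethyloct-6-en-4-yn-2-one | CC(=O)[C@](C)(O)C#C/C(C)=C\CO[Si](C)(C)C(C)(C)C | intermediate
5 | (3R,6Z)-8-[(tert-butyldimethylsilyl)oxy]-3,6-dimethyl-2,3-bis[(trimethylsilyl)oxy]octa-1,6-dien-4-yne | C=C(O[Si](C)(C)C)[C@](C)(O[Si](C)(C)C)C#C/C(C)=C\CO[Si](C)(C)C(C)(C)C | intermediate (not isolated)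
6 | (3R,6Z)-8-[(tert-butyldimethylsilyl)oxy]-3,6-dimethyl-1,3-bis[(trimethylsilyl)oxy]oct-6-en-4-yn-2-one | C[Si](C)(C)OCC(=O)[C@](C)(O[Si](C)(C)C)C#C/C(C)=C\CO[Si](C)(C)C(C)(C)C | intermediate (not isolated)
7 | (3R,6Z)-8-[(tert-butyldimethylsilyl)oxy]-1,3-dihydroxy-3,6-dimethyloct-6-en-4-yn-2-one | OCC(=O)[C@](C)(O)C#C/C(C)=C\CO[Si](C)(C)C(C)(C)C | intermediate
8 | (3R,6Z)-1,8-bis[(tert-butyldimethylsilyl)oxy]-3-hydroxy-3,6-dimethyloct-6-en-4-yn-2-one | CC(C)(C)[Si](C)(C)OCC(=O)[C@](C)(O)C#C/C(C)=C\CO[Si](C)(C)C(C)(C)C | intermediate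
9 | methyl acrylate | C=CC(=O)OC | starting material
10 | 2,2-dimethoxyacetaldehyde | COC(OC)C=O | starting material
11 | methyl 3-hydroxy-4,4-dimethoxy-2-methylidenebutanoate (racemic) | C=C(C(=O)OC)C(O)C(OC)OC | intermediate
12 | methyl (2Z)-2-(bromomethyl)-4,4-dimethoxybut-2-enoate | COC(OC)/C=C(\CBr)C(=O)OC | intermediate (not isolated)
13 | methyl (2Z)-2-(bromomethyl)-4-oxobut-2-enoate | O=C/C=C(\CBr)C(=O)OC | intermediate
14 | (1Z,3R,6Z)-1,8-bis[(tert-butyldimethylsilyl)oxy]-2,3-bis[(dibutylboranyl)oxy]-3,6-dimethylocta-1,6-dien-4-yne | CCCCB(CCCC)O/C(=C\O[Si](C)(C)C(C)(C)C)[C@](C)(OB(CCCC)CCCC)C#C/C(C)=C\CO[Si](C)(C)C(C)(C)C | intermediate (not isolated)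
15 | methyl (2Z,4S,5R,7R,10Z)-2-(bromomethyl)-5,12-bis[(tert-butyldimethylsilyl)oxy]-4,7-dihydroxy-7,10-dimethyl-6-oxododeca-2,10-dien-8-ynoate | COC(=O)/C(CBr)=C/[C@H](O)[C@@H](O[Si](C)(C)C(C)(C)C)C(=O)[C@](C)(O)C#C/C(C)=C\CO[Si](C)(C)C(C)(C)C | intermediate
16 | 2-methylpropanoyl chloride | CC(C)C(Cl)=O | starting material
17 | methyl (2Z,4S,5R,7R,10Z)-2-(bromomethyl)-5,12-bis[(tert-butyldimethylsilyl)oxy]-7-hydroxy-7,10-dimethyl-4-[(2-methylpropanoyl)oxy]-6-oxododeca-2,10-dien-8-ynoate | COC(=O)/C(CBr)=C/[C@H](OC(=O)C(C)C)[C@@H](O[Si](C)(C)C(C)(C)C)C(=O)[C@](C)(O)C#C/C(C)=C\CO[Si](C)(C)C(C)(C)C | intermediate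
18 | methyl (2Z,4S,5R)-2-(bromomethyl)-5-[(tert-butyldimethylsilyl)oxy]-5-[(2R)-5-{(2Z)-4-[(tert-butyldimethylsilyl)oxy]but-2-en-2-yl}-2-methyl-3-oxo-2,3-dihydrofuran-2-yl]-4-[(2-methylpropanoyl)oxy]pent-2-enoate | COC(=O)/C(CBr)=C/[C@H](OC(=O)C(C)C)[C@@H](O[Si](C)(C)C(C)(C)C)[C@@]1(C)OC(=CC1=O)/C(C)=C\CO[Si](C)(C)C(C)(C)C | intermediate
19 | methyl (2Z,4S,5R)-2-(bromomethyl)-5-hydroxy-5-{(2R)-5-[(2Z)-4-hydroxybut-2-en-2-yl]-2-methyl-3-oxo-2,3-dihydrofuran-2-yl}-4-[(2-methylpropanoyl)oxy]pent-2-enoate | COC(=O)/C(CBr)=C/[C@H](OC(=O)C(C)C)[C@@H](O)[C@@]1(C)OC(=CC1=O)/C(C)=C\CO | intermediate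
20 | methyl (2Z,4S,5R)-2-(bromomethyl)-5-hydroxy-5-{(2R)-2-methyl-3-oxo-5-[(2Z)-4-oxobut-2-en-2-yl]-2,3-dihydrofuran-2-yl}-4-[(2-methylpropanoyl)oxy]pent-2-enoate | COC(=O)/C(CBr)=C/[C@H](OC(=O)C(C)C)[C@@H](O)[C@@]1(C)OC(=CC1=O)/C(C)=C\C=O | intermediate
21 | methyl 2-[(4Z,6R,7S,8S,9R,10R)-6,9-dihydroxy-4,10-dimethyl-8-(2-methylpropanoyloxy)-1-oxo-3,10-epoxycyclodeca-2,4-dien-7-yl]prop-2-enoate (germacrane numbering) | COC(=O)C(=C)[C@@H]1[C@H](OC(=O)C(C)C)[C@@H](O)[C@@]2(C)OC(=CC2=O)/C(C)=C\[C@H]1O | intermediate (not isolated)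
22 | (4Z,6R,7S,8S,9R,10R)-9-hydroxy-8-(2-methylpropanoyloxy)-1-oxo-3,10-epoxygermacra-2,4,11(13)-trien-12,6-olide (CNP0265772.1) | C=C1C(=O)O[C@@H]2/C=C(/C)C3=CC(=O)[C@](C)(O3)[C@H](O)[C@@H](OC(=O)C(C)C)[C@@H]12 | target

## Step count and risks

Total: 12 steps. Longest linear sequence: 10 steps (steps 1–4 and 7–12); steps 5–6 make the bromo enal 13.

**Step 2 (proposed new method).** Risks are modest enantioselectivity, slow turnover with an aliphatic diketone, and self-condensation of biacetyl. The fallback uses known chemistry, sets out from 2 and comes back at 4. The established catalytic enantioselective alkynylation of α-keto esters (the rhodium phebox acetate catalyst of the enantiomeric series that gives (R)-F1, or Zn(OTf)2/chiral amino alcohol/Et3N) is run on 2 and methyl pyruvate (CC(=O)C(=O)OC, seven non-hydrogen atoms). This gives methyl (2R,5Z)-7-[(tert-butyldimethylsilyl)oxy]-2-hydroxy-2,5-dimethylhept-5-en-3-ynoate F1. MeNH(OMe)·HCl/iPrMgCl in THF converts it into the Weinreb amide (2R,5Z)-7-[(tert-butyldimethylsilyl)oxy]-2-hydroxy-N-methoxy-N,2,5-trimethylhept-5-en-3-ynamide F2, and MeMgBr (THF, 0 °C) gives 4. This costs two extra steps.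

**Step 7.** The sense and level of facial induction from the C1 centre (methyl against alkynyl) rests on a model, not on close precedent; retro-aldol on work-up is a second risk. The fallback sets out from 8 and comes back at 15; it replaces substrate control in a closed boron transition state by catalyst control in an open one. TMSOTf/Et3N converts 8 into the silyl enol ether (1Z,3R,6Z)-1,8-bis[(tert-butyldimethylsilyl)oxy]-3,6-dimethyl-2,3-bis[(trimethylsilyl)oxy]octa-1,6-dien-4-yne F3. A Mukaiyama aldol addition of F3 to 13 follows, catalysed by the chiral acyloxyborane made from BH3·THF and the appropriate enantiomer of 2-O-(2,6-diisopropoxybenzoyl)tartaric acid (syn-selective whatever the enol ether geometry, EtCN, −78 °C). It gives methyl (2Z,4S,5R,7R,10Z)-2-(bromomethyl)-5,12-bis[(tert-butyldimethylsilyl)oxy]-7,10-dimethyl-6-oxo-4,7-bis[(trimethylsilyl)oxy]dodeca-2,10-dien-8-ynoate F4. Citric acid in MeOH removes the two trimethylsilyl groups to give 15.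

**Step 12.** Risks are oligomerisation at the ten-membered ring size, the wrong C6/C7 diastereomer, and Z-to-E isomerisation of the enal. The fallback sets out from 19 and comes back at 22; it replaces the closed chromium transition state by a Lewis-acid promoted open-chain allylstannane addition. Me3SnSnMe3 with Pd(PPh3)4 (zerovalent palladium, 5 mol%, THF) converts the allylic bromide of 19 into methyl (2Z,4S,5R)-5-hydroxy-5-{(2R)-5-[(2Z)-4-hydroxybut-2-en-2-yl]-2-methyl-3-oxo-2,3-dihydrofuran-2-yl}-4-[(2-methylpropanoyl)oxy]-2-[(trimethylstannyl)methyl]pent-2-enoate F5. MnO2 (CH2Cl2) gives the enal methyl (2Z,4S,5R)-5-hydroxy-5-{(2R)-2-methyl-3-oxo-5-[(2Z)-4-oxobut-2-en-2-yl]-2,3-dihydrofuran-2-yl}-4-[(2-methylpropanoyl)oxy]-2-[(trimethylstannyl)methyl]pent-2-enoate F6. BF3·OEt2 (CH2Cl2, −78 °C, 1 mM) closes the C6–C7 bond to 21, which lactonises on acid work-up to 22.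

## Further compounds

F1 | step 2 | methyl (2R,5Z)-7-[(tert-butyldimethylsilyl)oxy]-2-hydroxy-2,5-dimethylhept-5-en-3-ynoate | COC(=O)[C@](C)(O)C#C/C(C)=C\CO[Si](C)(C)C(C)(C)C
F2 | step 2 | (2R,5Z)-7-[(tert-butyldimethylsilyl)oxy]-2-hydroxy-N-methoxy-N,2,5-trimethylhept-5-en-3-ynamide | CON(C)C(=O)[C@](C)(O)C#C/C(C)=C\CO[Si](C)(C)C(C)(C)C
F3 | step 7 | (1Z,3R,6Z)-1,8-bis[(tert-butyldimethylsilyl)oxy]-3,6-dimethyl-2,3-bis[(trimethylsilyl)oxy]octa-1,6-dien-4-yne | C[Si](C)(C)O/C(=C\O[Si](C)(C)C(C)(C)C)[C@](C)(O[Si](C)(C)C)C#C/C(C)=C\CO[Si](C)(C)C(C)(C)C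
F4 | step 7 | methyl (2Z,4S,5R,7R,10Z)-2-(bromomethyl)-5,12-bis[(tert-butyldimethylsilyl)oxy]-7,10-dimethyl-6-oxo-4,7-bis[(trimethylsilyl)oxy]dodeca-2,10-dien-8-ynoate | COC(=O)/C(CBr)=C/[C@H](O[Si](C)(C)C)[C@@H](O[Si](C)(C)C(C)(C)C)C(=O)[C@](C)(O[Si](C)(C)C)C#C/C(C)=C\CO[Si](C)(C)C(C)(C)C
F5 | step 12 | methyl (2Z,4S,5R)-5-hydroxy-5-{(2R)-5-[(2Z)-4-hydroxybut-2-en-2-yl]-2-methyl-3-oxo-2,3-dihydrofuran-2-yl}-4-[(2-methylpropanoyl)oxy]-2-[(trimethylstannyl)methyl]pent-2-enoate | COC(=O)/C(C[Sn](C)(C)C)=C/[C@H](OC(=O)C(C)C)[C@@H](O)[C@@]1(C)OC(=CC1=O)/C(C)=C\CO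
F6 | step 12 | methyl (2Z,4S,5R)-5-hydroxy-5-{(2R)-2-methyl-3-oxo-5-[(2Z)-4-oxobut-2-en-2-yl]-2,3-dihydrofuran-2-yl}-4-[(2-methylpropanoyl)oxy]-2-[(trimethylstannyl)methyl]pent-2-enoate | COC(=O)/C(C[Sn](C)(C)C)=C/[C@H](OC(=O)C(C)C)[C@@H](O)[C@@]1(C)OC(=CC1=O)/C(C)=C\C=O
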